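Two questions stand over these flasks: how much ring each holds at the end, and how that row runs with the charge.

| setting | oak | elm | alder |
|---|---|---|---|
| starting material | 0.50 M | 1.0 M | 2.0 M |
| gas | 200 mM (held) | 200 mM (held) | 200 mM (held) |
| time | 30 min | 30 min | 30 min |

- [ring] at the end for oak, elm, alder, in this order
- the course of these numbers from the first flask to the last (falls, then rises / hardly changes / falls all the way / rises, then falls / rises all the way)

    activated form → side product (k1 = 0.043 min⁻¹)
    activated form → ring (k2 = 0.096 min⁻¹)
    starting material + activated form → open dimer (k3 = 0.073 L mol⁻¹ min⁻¹)
    gas ⇌ activator, rate k4*(csat - [activator]) (k4 = 0.20 min⁻¹, csat = 200 mM)
    starting material + activator → activated form (k5 = 5.5 L mol⁻¹ min⁻¹)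

- in percentages every species weighs as the starting material in it: one open dimer counts as two
- at the start none of activator is dissolved
- "hardly changes" means that all values lie within two and a half points (for a concentration: within two and a half percent of the largest)
- run time (oak): 30 min

In oak, dissolved activator has a half-life of 0.25 min against starting material as charged, while gas transfer needs 3.47 min. So in oak, while [starting material] stays near its charge, transfer is the rate-limiting step, and the gas enters at close to 0.0400 M min⁻¹. Integrating that constant rate over 30 min gives the supply ceiling, the amount of activator that crosses with [activator] held at zero: 1.20 M. The charges of oak and elm stand below it, and the charge of alder above it.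

Two extreme versions can be reckoned by hand, each taking the smaller of charge and ceiling as what gets activated. Without the dimer step, ring takes 69.1% of the activated form, and the row reads 0.345 M, 0.691 M, 0.829 M. With [starting material] held at its charge, the dimer step becomes pseudo-first-order, and the selectivity for ring drops to 54.7%, 45.3% and 33.7% in oak, elm and alder. That row reads 0.274 M, 0.453 M, 0.404 M, so in this version alder stands below elm.

The real [starting material] lies between zero and the charge, which raises the selectivity above the second version. Activated form still unclosed at the end, and the starting material taken up by the dimer step, both lower the yield. This reckoning commits to a row near the second version.

The forecast reads 0.29 M, 0.46 M, 0.41 M, rises, then falls, on these grounds: "Alder is still supply-limited at the end with about half a molar unreacted and loses more activated form to dimer, so its ring falls a little below elm's". Its numbers stand slightly above those of this reckoning, with the same shape.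

The simulation gives 0.291 M, 0.448 M, 0.415 M: rises, then falls. Alder still holds 25.0% of its starting material at 30.0 min. In alder, ring, side product, activated form and the activated unit of each open dimer come to 1.15 M, and with dissolved activator to 1.16 M, below the ceiling of 1.20 M. The row turns at a charge of 1.2 M, level with that ceiling.

(The numbers are made up; the flask was simulated.)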